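**Retrosynthetic overview**
1. The target comes from its bis-methyl ether by O-demethylation; the side chain is finished by a C13–C14 bond between a C11 vinyl group and a chiral-pool C3 bromide, and the C6 ester is put in by directed ortho-lithiation.
2. The C4–C11 bond and the C11 stereocentre come from branched allylation of a β-tetralone at C4 with but-2-yne (new rhodium-hydride coupling); the C3 carbonyl is then removed.
3. Key disconnection: the six-membered carbocycle is made by one-carbon ring expansion (1,2-aryl shift, diazo insertion) of a chiral 3-methylindan-1-one, which places the carbonyl next to C4.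
4. The indanone comes from Friedel–Crafts acylation of (R)-3-arylbutanoic acid, itself from stereoinvertive opening of (S)-β-butyrolactone by ortho-metalated 1,2-dimethoxybenzene (from catechol).
5. Ring order: aromatic ring (catechol), then the five-membered ring, then its expansion to the six-membered ring.

Assumption: positions are given in serrulatane numbering (C1 ring CH–CH3, C4 ring CH with the side chain, C6 ester, C7/C8 oxygens, C11 and C15 side-chain stereocentres, C16 the CH2OH carbon); in step 5 the ligand antipode that gives (S) at C11 is the one used.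

**Step 1**
Reactants: 1 catechol (benzene-1,2-diol)
Product: 2 1,2-dimethoxybenzene
Conditions: MeI, K2CO3, acetone, reflux
Reagents that add atoms: iodomethane (CI)
Why: Williamson ether synthesis (double O-methylation) gives the dimethyl ether, which protects the catechol and later directs both ortho-lithiations; no stereocentre is involved.

**Step 2**
Reactants: 2 1,2-dimethoxybenzene; 3 (4S)-4-methyloxetan-2-one ((S)-β-butyrolactone)
Product: 6 (3R)-3-(2,3-dimethoxyphenyl)butanoic acid, via 2,3-dimethoxyphenyllithium 4 (not isolated), via 2,3-dimethoxyphenylmagnesium bromide 5 (not isolated)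
Conditions: n-BuLi, TMEDA, Et2O, 0 °C to rt; MgBr2·OEt2, −20 °C; CuBr·SMe2 (10 mol %), then 3 in THF, −30 to 0 °C; aq. HCl
Reagents that add atoms: none
Why: Directed ortho-lithiation, transmetalation and copper-catalysed SN2 opening of the β-lactone at its alkyl C–O bond form the C8a–C1 bond, and clean inversion of the (S)-lactone carbon sets C1 as (R).

**Step 3**
Reactants: 6 (3R)-3-(2,3-dimethoxyphenyl)butanoic acid
Product: 7 (3R)-4,5-dimethoxy-3-methyl-2,3-dihydro-1H-inden-1-one
Conditions: Eaton's reagent (P2O5 in MeSO3H) as solvent, 40 °C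
Reagents that add atoms: none
Why: Intramolecular Friedel–Crafts acylation closes the five-membered ring at the only free ortho position (para to a methoxy group), and the stereocentre, β to the new carbonyl, is not touched.

**Step 4**
Reactants: 7 (3R)-4,5-dimethoxy-3-methyl-2,3-dihydro-1H-inden-1-one
Product: 9 (4R)-5,6-dimethoxy-4-methyl-3,4-dihydronaphthalen-2(1H)-one, via 1-trimethylsilyl ketone 8 (not isolated)
Conditions: TMSCHN2, BF3·OEt2, CH2Cl2, −78 to −20 °C; then 1 M HCl, THF, rt
Reagents that add atoms: trimethylsilyldiazomethane (C[Si](C)(C)C=[N+]=[N-])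
Why: Lewis-acid-promoted diazoalkane homologation (Tiffeneau–Demjanov-type one-carbon ring expansion) in which the electron-rich aryl carbon (para-methoxy) makes the 1,2-shift with loss of N2 and inserts C4 between arene and carbonyl, the bulky silyl group blocking a second insertion before protodesilylation; C1 is not involved.

**Step 5**
Reactants: 9 (4R)-5,6-dimethoxy-4-methyl-3,4-dihydronaphthalen-2(1H)-one; 10 but-2-yne
Product: 12 (1S,4R)-1-[(2S)-but-3-en-2-yl]-5,6-dimethoxy-4-methyl-3,4-dihydronaphthalen-2(1H)-one, via buta-1,2-diene 11 (not isolated)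
Conditions: [Rh(cod)Cl]2 (2.5 mol %), DTBM-SEGPHOS (6 mol %, one antipode), PhCO2H (20 mol %), ClCH2CH2Cl, 70 °C, sealed tube
Reagents that add atoms: none
Why: Proposed new method: a rhodium hydride formed from [Rh(cod)Cl]2, the bisphosphine and PhCO2H isomerises but-2-yne to buta-1,2-diene and adds to it to give a π-(1-methylallyl) intermediate on rhodium, which the conjugated enol of the β-tetralone (an α-aryl ketone of pKa about 17, C-nucleophilic at C4) attacks at the substituted terminus in a fully atom-economic one-to-one addition, so the C4–C11 bond forms with the chiral ligand fixing C11 as (S) and the pseudoaxial C1 methyl group steering attack to the opposite face (C4 trans to C1, which should also be the more stable epimer of this enolisable centre); the closest known reaction type is the rhodium-hydride-catalysed branched allylation of 1,3-dicarbonyl pronucleophiles and aldehyde-derived enamines with methyl-substituted alkynes or allenes.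

**Step 6**
Reactants: 12 (1S,4R)-1-[(2S)-but-3-en-2-yl]-5,6-dimethoxy-4-methyl-3,4-dihydronaphthalen-2(1H)-one
Product: 14 (1S,4R)-1-[(2S)-but-3-en-2-yl]-5,6-dimethoxy-4-methyl-1,2,3,4-tetrahydronaphthalene, via tosylhydrazone 13 (not isolated)
Conditions: TsNHNH2, EtOH, 60 °C; then catecholborane, CHCl3, 0 °C; NaOAc·3H2O, reflux
Reagents that add atoms: none
Why: Caglioti–Kabalka deoxygenation (hydride addition to the tosylhydrazone C=N, then loss of sulfinate and N2 from the diazene) turns C3 into CH2 without touching the alkene or C1 and C11, and any epimerisation at C4 at the hydrazone stage only funnels to the same trans isomer.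

**Step 7**
Reactants: 14 (1S,4R)-1-[(2S)-but-3-en-2-yl]-5,6-dimethoxy-4-methyl-1,2,3,4-tetrahydronaphthalene
Product: 16 methyl (5R,8S)-8-[(2S)-but-3-en-2-yl]-3,4-dimethoxy-5-methyl-5,6,7,8-tetrahydronaphthalene-2-carboxylate, via aryllithium 15 (not isolated)
Conditions: s-BuLi, TMEDA, Et2O, −78 to −20 °C; then ClCO2Me (excess), −78 °C
Reagents that add atoms: methyl chloroformate (COC(=O)Cl)
Why: Directed ortho-lithiation (C6 is the only aromatic C–H ortho to a methoxy group) followed by acylation with the chloroformate installs the methyl ester; no stereocentre is affected.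

**Step 8**
Reactants: 16 methyl (5R,8S)-8-[(2S)-but-3-en-2-yl]-3,4-dimethoxy-5-methyl-5,6,7,8-tetrahydronaphthalene-2-carboxylate; 17 (2R)-3-bromo-2-methylpropan-1-ol
Product: 18 methyl (5R,8S)-8-[(2S,6S)-7-hydroxy-6-methylheptan-2-yl]-3,4-dimethoxy-5-methyl-5,6,7,8-tetrahydronaphthalene-2-carboxylate
Conditions: NiBr2·diglyme (10 mol %), 4,4'-di-tert-butyl-2,2'-bipyridine (12 mol %), (EtO)2MeSiH, Na2CO3, DMA, 30 °C
Reagents that add atoms: none
Why: Nickel-hydride-catalysed anti-Markovnikov reductive hydroalkylation of the terminal alkene with the primary alkyl bromide forms the C13–C14 bond under conditions that tolerate the free hydroxyl and the ester, and C15 comes unchanged from the chiral-pool bromide because the radical forms on the neighbouring CH2.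

**Step 9**
Reactants: 18 methyl (5R,8S)-8-[(2S,6S)-7-hydroxy-6-methylheptan-2-yl]-3,4-dimethoxy-5-methyl-5,6,7,8-tetrahydronaphthalene-2-carboxylate
Product: 19 methyl (5R,8S)-3,4-dihydroxy-8-[(2S,6S)-7-hydroxy-6-methylheptan-2-yl]-5-methyl-5,6,7,8-tetrahydronaphthalene-2-carboxylate (CNP0135649.1)
Conditions: BBr3, CH2Cl2, −78 to 0 °C; then H2O
Reagents that add atoms: none
Why: Lewis-acid cleavage of both aryl methyl ethers (BBr3 demethylation) frees the catechol, while the methyl ester, the primary alcohol (returned from its borate on work-up) and all four stereocentres stay intact.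

**Compound list**
1 | catechol (benzene-1,2-diol) | Oc1ccccc1O | starting material
2 | 1,2-dimethoxybenzene | COc1ccccc1OC | intermediate
3 | (4S)-4-methyloxetan-2-one ((S)-β-butyrolactone) | C[C@H]1CC(=O)O1 | starting material
4 | (2,3-dimethoxyphenyl)lithium | [Li]c1cccc(OC)c1OC | intermediate
5 | (2,3-dimethoxyphenyl)magnesium bromide | Br[Mg]c1cccc(OC)c1OC | intermediate
6 | (3R)-3-(2,3-dimethoxyphenyl)butanoic acid | c1ccc(c(OC)c1OC)[C@H](C)CC(=O)O | intermediate
7 | (3R)-4,5-dimethoxy-3-methyl-2,3-dihydro-1H-inden-1-one | c1cc2c(c(OC)c1OC)[C@H](C)CC2=O | intermediate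
8 | (4R)-5,6-dimethoxy-4-methyl-1-(trimethylsilyl)-3,4-dihydronaphthalen-2(1H)-one (both C1 epimers) | c1cc2c(c(OC)c1OC)[C@H](C)CC(=O)C2[Si](C)(C)C | intermediate
9 | (4R)-5,6-dimethoxy-4-methyl-3,4-dihydronaphthalen-2(1H)-one | c1cc2c(c(OC)c1OC)[C@H](C)CC(=O)C2 | intermediate
10 | but-2-yne | CC#CC | starting material
11 | buta-1,2-diene | C=C=CC | intermediate
12 | (1S,4R)-1-[(2S)-but-3-en-2-yl]-5,6-dimethoxy-4-methyl-3,4-dihydronaphthalen-2(1H)-one | c1cc2c(c(OC)c1OC)[C@H](C)CC(=O)[C@H]2[C@@H](C)C=C | intermediate
13 | N'-[(1S,4R)-1-[(2S)-but-3-en-2-yl]-5,6-dimethoxy-4-methyl-3,4-dihydronaphthalen-2(1H)-ylidene]-4-methylbenzenesulfonohydrazide | c1cc2c(c(OC)c1OC)[C@H](C)CC(=NNS(=O)(=O)c3ccc(C)cc3)[C@H]2[C@@H](C)C=C | intermediate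
14 | (1S,4R)-1-[(2S)-but-3-en-2-yl]-5,6-dimethoxy-4-methyl-1,2,3,4-tetrahydronaphthalene | c1cc2c(c(OC)c1OC)[C@H](C)CC[C@H]2[C@@H](C)C=C | intermediate
15 | [(5R,8S)-8-[(2S)-but-3-en-2-yl]-3,4-dimethoxy-5-methyl-5,6,7,8-tetrahydronaphthalen-2-yl]lithium | [Li]c1cc2c(c(OC)c1OC)[C@H](C)CC[C@H]2[C@@H](C)C=C | intermediate
16 | methyl (5R,8S)-8-[(2S)-but-3-en-2-yl]-3,4-dimethoxy-5-methyl-5,6,7,8-tetrahydronaphthalene-2-carboxylate | COC(=O)c1cc2c(c(OC)c1OC)[C@H](C)CC[C@H]2[C@@H](C)C=C | intermediate
17 | (2R)-3-bromo-2-methylpropan-1-ol | BrC[C@H](C)CO | starting material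
18 | methyl (5R,8S)-8-[(2S,6S)-7-hydroxy-6-methylheptan-2-yl]-3,4-dimethoxy-5-methyl-5,6,7,8-tetrahydronaphthalene-2-carboxylate | COC(=O)c1cc2c(c(OC)c1OC)[C@H](C)CC[C@H]2[C@@H](C)CCC[C@H](C)CO | intermediate
19 | methyl (5R,8S)-3,4-dihydroxy-8-[(2S,6S)-7-hydroxy-6-methylheptan-2-yl]-5-methyl-5,6,7,8-tetrahydronaphthalene-2-carboxylate (CNP0135649.1) | COC(=O)c1cc2c(c(O)c1O)[C@H](C)CC[C@H]2[C@@H](C)CCC[C@H](C)CO | target

**Step count and risks**
Total step count: 9. Longest linear sequence: 9 (1 to 19).

The three steps most likely to fail: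

Step 4 (ring expansion). The carbonyl is a deactivated p-alkoxyaryl ketone, and alkyl instead of aryl migration or a second homologation could cut the yield. The fallback sets out from 7. Wittig methylenation (Ph3PCH3Br, KOt-Bu, THF) gives (3R)-4,5-dimethoxy-3-methyl-1-methylidene-2,3-dihydro-1H-indene F1. Oxidative rearrangement of F1 with PhI(OH)OTs in 95 % MeOH then moves the aryl group onto the exocyclic carbon (the known Wittig/ring-expansion route to β-tetralones). This comes back to the route at 9.

Step 5 (the proposed new coupling). The β-tetralone may be too weak a pronucleophile for the rhodium allyl intermediate, or ligand control at C11 may be poor. The fallback uses known, substrate-controlled chemistry and sets out from 9. Condensation with (E)-but-2-en-1-ol (cat. TsOH, toluene, azeotropic removal of water) gives the crotyl enol ether (1R)-3-[(2E)-but-2-en-1-yloxy]-7,8-dimethoxy-1-methyl-1,2-dihydronaphthalene F2. Heating F2 (xylene, 140 °C) brings about the Claisen rearrangement on the face away from the C1 methyl group. The chair transition state with the (E)-crotyl methyl equatorial gives the (1S, side-chain 2S) relationship. This comes back to the route at 12.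

Step 8 (nickel-hydride hydroalkylation). The branched allylic position next to the alkene, the β-branched bromide and the free hydroxyl may lower the yield or cause chain walking. The fallback sets out from 16 and 17. Coupling of 17 with CH2=CHMgBr (3 equiv, Li2CuCl4 cat., THF) gives (2S)-2-methylpent-4-en-1-ol F3. Cross-metathesis of 16 with F3 (second-generation Hoveyda–Grubbs catalyst, CH2Cl2, 40 °C) gives methyl (5R,8S)-8-[(2S,3E,6S)-7-hydroxy-6-methylhept-3-en-2-yl]-3,4-dimethoxy-5-methyl-5,6,7,8-tetrahydronaphthalene-2-carboxylate F4. Hydrogenation of F4 (H2, Pd/C, EtOAc) comes back to the route at 18.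

**Further compounds**
F1 | step 4 | (3R)-4,5-dimethoxy-3-methyl-1-methylidene-2,3-dihydro-1H-indene | c1cc2c(c(OC)c1OC)[C@H](C)CC2=C
F2 | step 5 | (1R)-3-[(2E)-but-2-en-1-yloxy]-7,8-dimethoxy-1-methyl-1,2-dihydronaphthalene | c1cc2c(c(OC)c1OC)[C@H](C)CC(OC/C=C/C)=C2
F3 | step 8 | (2S)-2-methylpent-4-en-1-ol | C=CC[C@H](C)CO
F4 | step 8 | methyl (5R,8S)-8-[(2S,3E,6S)-7-hydroxy-6-methylhept-3-en-2-yl]-3,4-dimethoxy-5-methyl-5,6,7,8-tetrahydronaphthalene-2-carboxylate | COC(=O)c1cc2c(c(OC)c1OC)[C@H](C)CC[C@H]2[C@@H](C)/C=C/C[C@H](C)CO
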